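**Retrosynthetic overview**
1. Feature: in the dihydrofuran ring (O1, C2, C3, C3a, C7a; benzofuran numbering) the C2–C3 bond links the O1-bearing methine C2 to the benzylic carbinol C3. O1 and the C3 hydroxyl are anti along C3a–C3–C2–side chain, so side chain and OH are trans on the ring. An E 3-oxyallylboron reagent leaves this relationship when its oxygen-bearing carbon adds to an aldehyde.
2. Late cuts: free the ring B phenol from its allyl ether, then cut the enone C=C (Claisen–Schmidt) to a C5 acetyl compound and 4-(allyloxy)benzaldehyde.
3. Side chain: C2–CMe2OH comes from methyl addition to a C2 acetyl group, which comes from Markovnikov oxidation of a C2 vinyl group while O3 is silylated.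
4. Key cut C2–C3: the vinyl carbinol opens to a formyl group at C3 and an E ArO–CH=CH–CH2–Bpin unit hung on O1. This pair cannot be stored together, so it is released in the flask from the stable E alkenylboronate ether by an iridium hydride 1,3-hydrogen shift under a chiral phosphoric acid.
5. Ring order: ring A (resacetophenone) and ring B are bought. The dihydrofuran ring is the only ring made (step 3). Its ether precursor comes from C3 formylation and O-alkylation of resacetophenone.

Key step: step 3

Assumption: the sense of induction of (R)-TRIP is carried over from its intermolecular allylborations of benzaldehydes (delivery to the Re face), and (S)-TRIP is used if the tethered case answers the other way; the E chloropropenyl pinacolboronate is taken as a catalogue compound (otherwise one hydroboration of propargyl chloride with pinacolborane).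

**Step 1**
Reactants: 1 2,4-dihydroxyacetophenone
Product: 2 3-acetyl-2,6-dihydroxybenzaldehyde (3-formyl-2,4-dihydroxyacetophenone)
Conditions: hexamethylenetetramine, AcOH, 110 °C; then aq HCl, 100 °C
Reagents that add atoms: hexamethylenetetramine C1N2CN3CN1CN(C2)C3; water O
Why: Duff formylation, in which the iminium ions from hexamethylenetetramine attack ortho to a phenolic OH, the carbon between the two hydroxyls (ortho to both) being the expected site in hydrogen-bond-fixed resacetophenone, and the benzylamine stage is oxidised internally and hydrolysed to the aldehyde.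

**Step 2**
Reactants: 2 3-acetyl-2,6-dihydroxybenzaldehyde; 3 (E)-3-chloroprop-1-en-1-ylboronic acid pinacol ester
Product: 4 3-acetyl-2-hydroxy-6-{[(2E)-3-(4,4,5,5-tetramethyl-1,3,2-dioxaborolan-2-yl)prop-2-en-1-yl]oxy}benzaldehyde
Conditions: K2CO3 (1.1 equiv), NaI (cat.), DMF, 40 °C
Reagents that add atoms: none
Why: Williamson etherification (SN2 at the allylic chloride), in which one equivalent of carbonate should ionise only the more acidic hydroxyl para to the acetyl group while the other stays locked in a hydrogen bond to the ketone, and the alkenyl pinacolboronate is inert to carbonate in dry DMF so its E geometry is carried over.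

**Step 3**
Reactants: 4 3-acetyl-2-hydroxy-6-{[(2E)-3-(pinacolatoboryl)prop-2-en-1-yl]oxy}benzaldehyde
Product: 7 1-[(2R,3S)-2-ethenyl-3,4-dihydroxy-2,3-dihydro-1-benzofuran-5-yl]ethanone (trans), via E gamma-aryloxyallyl pinacolboronate 5 (not isolated), via O3 pinacol borate 6 (not isolated)
Conditions: [Ir(cod)(PPh2Me)2]PF6 (3 mol %, activated with H2, then purged with Ar), (R)-TRIP (10 mol %), 4 Å MS, CH2Cl2, 0 °C to rt; aq NaHCO3 work-up
Reagents that add atoms: none
Why: Proposed new method: the H2-activated cationic iridium hydride moves the C=C of 4 by one position (net 1,3-hydrogen shift) from the boron side to the O1 side to give E enol ether 5, in which boron coordinates the adjacent formyl oxygen while the O1-bearing gamma carbon bonds to the formyl carbon inside a chair-shaped six-membered array (SE2' allyl transfer), giving borate 6 that water cleaves to 7, and the irreversible closure drains the isomerisation equilibrium. The closest known reaction types are the iridium-catalysed isomerisation of 3-alkoxy-1-alkenylboronates to E gamma-alkoxyallylboronates with ring-closing allylboration to trans-2-vinyl-3-hydroxy tetrahydropyrans and oxepanes, the one-pot iridium/chiral phosphoric acid isomerisation–allylboration of 1-alkenylboronates with aldehydes, and the phosphoric acid-catalysed anti-alkoxyallylboration of aldehydes; the aryl ether tether, the five-membered closure and the enantioselective tethered version are new. The dihydrofuran ring is closed in the 5-exo-trig mode, the C=O pi bond that breaks lying outside the new ring. C2 is fixed relative to C3 by the E geometry of 5: O1 on C2 and C3a on C3 both take equatorial sites of the chair and are spanned by the arene, so H2 and H3 end up anti and the vinyl group and O3 trans. C3 (S) is fixed by (R)-TRIP, which hydrogen-bonds to the pseudo-axial pinacol oxygen and to the axial formyl hydrogen and should thereby expose the Re face (O > C3a > H) of the aldehyde; since this two-point contact needs the formyl hydrogen axial, the acid accelerates only the aryl-equatorial chair and so also supports the trans outcome. The step needs the acid-bound closure to outrun the acid-free one and the aldehyde to react instead of the ketone: gamma-oxygenated pinacol allylboronates are intrinsically sluggish, slow release keeps 5 below the acid concentration, and the hydrogen-bonded acetyl group sits para to O1, out of reach of the short tether.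

**Step 4**
Reactants: 7 1-[(2R,3S)-2-ethenyl-3,4-dihydroxy-2,3-dihydro-1-benzofuran-5-yl]ethanone
Product: 9 1-[(2R,3S)-3-(tert-butyldimethylsilyloxy)-2-ethenyl-4-hydroxy-2,3-dihydro-1-benzofuran-5-yl]ethanone, via O3/O4 bis-silyl ether 8 (not isolated)
Conditions: TBSCl (3 equiv), imidazole (6 equiv), DMF, 35 °C; crude, then K2CO3 (cat.), MeOH, 0 °C
Reagents that add atoms: tert-butyldimethylsilyl chloride CC(C)(C)[Si](C)(C)Cl
Why: Exhaustive silyl ether formation followed by selective methanolysis of the aryl silyl ether, whose acyl-stabilised phenoxide is by far the better leaving group, should leave only O3 masked, which blocks retro-aldol cleavage and slows beta-elimination in the ketone made next.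

**Step 5**
Reactants: 9 1-[(2R,3S)-3-(tert-butyldimethylsilyloxy)-2-ethenyl-4-hydroxy-2,3-dihydro-1-benzofuran-5-yl]ethanone
Product: 10 1-[(2S,3S)-5-acetyl-3-(tert-butyldimethylsilyloxy)-4-hydroxy-2,3-dihydro-1-benzofuran-2-yl]ethanone
Conditions: Pd(Quinox)Cl2 (5 mol %; Quinox = 2-(4,5-dihydrooxazol-2-yl)quinoline), AgSbF6 (12 mol %), aq TBHP, CH2Cl2, 0 °C to rt
Reagents that add atoms: tert-butyl hydroperoxide CC(C)(C)OO
Why: Wacker-type oxidation with catalyst-controlled Markovnikov selectivity, since the cationic quinoline–oxazoline complex of divalent palladium with TBHP is known to turn protected allylic alcohols into alpha-oxy methyl ketones without aldehyde formation or loss of configuration at the alpha carbon, and the near-neutral medium should not trigger elimination across C2–C3, where H2 and O3 are syn.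

**Step 6**
Reactants: 10 1-[(2S,3S)-5-acetyl-3-(tert-butyldimethylsilyloxy)-4-hydroxy-2,3-dihydro-1-benzofuran-2-yl]ethanone
Product: 11 1-[(2S,3S)-3-(tert-butyldimethylsilyloxy)-4-hydroxy-2-(2-hydroxypropan-2-yl)-2,3-dihydro-1-benzofuran-5-yl]ethanone
Conditions: MeMgBr (2.3 equiv), LaCl3·2LiCl (0.3 equiv), THF, −78 to −40 °C; pH 7 buffer
Reagents that add atoms: methylmagnesium bromide C[Mg]Br
Why: Chemoselective Grignard 1,2-addition, in which the first equivalent turns the C4 phenol into a magnesium phenoxide chelated to the C5 acetyl group (a vinylogous carboxylate that is inert at low temperature), the second adds to the inductively activated alpha-aryloxy ketone with the lanthanum salt favouring addition over enolisation, and no stereocentre is made or touched.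

**Step 7**
Reactants: 11 1-[(2S,3S)-3-(tert-butyldimethylsilyloxy)-4-hydroxy-2-(2-hydroxypropan-2-yl)-2,3-dihydro-1-benzofuran-5-yl]ethanone
Product: 12 1-[(2S,3S)-3,4-dihydroxy-2-(2-hydroxypropan-2-yl)-2,3-dihydro-1-benzofuran-5-yl]ethanone
Conditions: TBAF/AcOH (1:1, 2 equiv), THF, 0 °C to rt
Reagents that add atoms: none
Why: Fluoride desilylation buffered with acetic acid avoids both the strong acid that would ionise or dehydrate the benzylic C3 alcohol and unbuffered alkoxide basicity.

**Step 8**
Reactants: 12 1-[(2S,3S)-3,4-dihydroxy-2-(2-hydroxypropan-2-yl)-2,3-dihydro-1-benzofuran-5-yl]ethanone; 13 4-(allyloxy)benzaldehyde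
Product: 14 (E)-3-[4-(allyloxy)phenyl]-1-[(2S,3S)-3,4-dihydroxy-2-(2-hydroxypropan-2-yl)-2,3-dihydro-1-benzofuran-5-yl]prop-2-en-1-one
Conditions: KOH (50 % aq), EtOH, rt; then AcOH to pH 6, 0 °C
Reagents that add atoms: none
Why: Claisen–Schmidt aldol condensation, in which 12 holds a single enolisable ketone, its enolate adds to the non-enolisable aldehyde 13 and E1cB loss of water gives the thermodynamically preferred E enone, the strongly basic medium keeps the product as the open chalcone phenoxide instead of the flavanone, and neither C2 nor C3 carries an acidic hydrogen.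

**Step 9**
Reactants: 14 (E)-3-[4-(allyloxy)phenyl]-1-[(2S,3S)-3,4-dihydroxy-2-(2-hydroxypropan-2-yl)-2,3-dihydro-1-benzofuran-5-yl]prop-2-en-1-one
Product: 15 brosimacutin G
Conditions: Pd(PPh3)4 (5 mol %), N-methylaniline (3 equiv), THF, rt
Reagents that add atoms: none
Why: Tsuji–Trost deallylation, in which zerovalent palladium ionises the aryl allyl ether to a pi-allyl complex and the phenoxide, N-methylaniline takes up the allyl group, and the neutral conditions spare the acid-labile benzylic alcohol, the tertiary alcohol and the enone.

**Compound list**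
1 | 2,4-dihydroxyacetophenone | CC(=O)c1ccc(O)cc1O | starting material
2 | 3-acetyl-2,6-dihydroxybenzaldehyde | CC(=O)c1ccc(O)c(C=O)c1O | intermediate
3 | (E)-3-chloroprop-1-en-1-ylboronic acid pinacol ester | ClC/C=C/B1OC(C)(C)C(C)(C)O1 | starting material
4 | 3-acetyl-2-hydroxy-6-{[(2E)-3-(pinacolatoboryl)prop-2-en-1-yl]oxy}benzaldehyde | CC(=O)c1ccc(OC/C=C/B2OC(C)(C)C(C)(C)O2)c(C=O)c1O | intermediate
5 | 3-acetyl-2-hydroxy-6-{[(1E)-3-(pinacolatoboryl)prop-1-en-1-yl]oxy}benzaldehyde (key-step precursor, not isolated) | CC(=O)c1ccc(O/C=C/CB2OC(C)(C)C(C)(C)O2)c(C=O)c1O | intermediate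
6 | O3 pinacol borate of 7, (2R,3S) (not isolated) | C=C[C@H]1Oc2ccc(C(C)=O)c(O)c2[C@@H]1OB3OC(C)(C)C(C)(C)O3 | intermediate
7 | 1-[(2R,3S)-2-ethenyl-3,4-dihydroxy-2,3-dihydro-1-benzofuran-5-yl]ethanone (trans) | C=C[C@H]1Oc2ccc(C(C)=O)c(O)c2[C@@H]1O | intermediate
8 | O3/O4 bis(tert-butyldimethylsilyl) ether of 7, (2R,3S) (not isolated) | C=C[C@H]1Oc2ccc(C(C)=O)c(O[Si](C)(C)C(C)(C)C)c2[C@@H]1O[Si](C)(C)C(C)(C)C | intermediate
9 | 1-[(2R,3S)-3-(tert-butyldimethylsilyloxy)-2-ethenyl-4-hydroxy-2,3-dihydro-1-benzofuran-5-yl]ethanone | C=C[C@H]1Oc2ccc(C(C)=O)c(O)c2[C@@H]1O[Si](C)(C)C(C)(C)C | intermediate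
10 | 1-[(2S,3S)-5-acetyl-3-(tert-butyldimethylsilyloxy)-4-hydroxy-2,3-dihydro-1-benzofuran-2-yl]ethanone | CC(=O)[C@H]1Oc2ccc(C(C)=O)c(O)c2[C@@H]1O[Si](C)(C)C(C)(C)C | intermediate
11 | 1-[(2S,3S)-3-(tert-butyldimethylsilyloxy)-4-hydroxy-2-(2-hydroxypropan-2-yl)-2,3-dihydro-1-benzofuran-5-yl]ethanone | CC(C)(O)[C@H]1Oc2ccc(C(C)=O)c(O)c2[C@@H]1O[Si](C)(C)C(C)(C)C | intermediate
12 | 1-[(2S,3S)-3,4-dihydroxy-2-(2-hydroxypropan-2-yl)-2,3-dihydro-1-benzofuran-5-yl]ethanone | CC(C)(O)[C@H]1Oc2ccc(C(C)=O)c(O)c2[C@@H]1O | intermediate
13 | 4-(allyloxy)benzaldehyde | C=CCOc1ccc(C=O)cc1 | starting material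
14 | O-allyl ether of brosimacutin G at the ring B phenol, (2S,3S), E enone | CC(C)(O)[C@H]1Oc2ccc(C(=O)/C=C/c3ccc(OCC=C)cc3)c(O)c2[C@@H]1O | intermediate
15 | brosimacutin G, (2S,3S), E enone | CC(C)(O)[C@H]1Oc2ccc(C(=O)/C=C/c3ccc(O)cc3)c(O)c2[C@@H]1O | target

**Total step count:** 9
**Longest linear sequence:** 9 steps (1 to 15; 3 and 13 are bought)

**Steps most likely to fail**

**Step 3 (labelled step).**
- Closure without the acid may compete with the acid-bound pathway and erode the enantiomeric purity.
- The short arene bridge may push the allyl transfer into the aryl-axial chair or a boat and erode the trans selectivity.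
- The iridium hydride may be held up by the hydroxy-aldehyde chelate, or may go on to isomerise the vinyl group of the product.

The fallback uses known chemistry and closes C2–O1 instead of C2–C3. It sets out from 2 and comes back at 12. Allyl bromide and K2CO3 in DMF etherify the hydroxyl para to the acetyl group to give 3-acetyl-6-(allyloxy)-2-hydroxybenzaldehyde F1. 2-Methylprop-1-enylmagnesium bromide (2.2 equiv, THF, −78 °C), whose first equivalent parks the ketone as its chelated phenoxide, adds to the aldehyde to give the racemic allylic alcohol F2. Sharpless kinetic resolution [Ti(OiPr)4, D-(−)-DIPT, TBHP, 4 Å MS, CH2Cl2, −20 °C] consumes the S alcohol as its erythro epoxy alcohol F3, which is separated, and leaves the R allylic alcohol F4. mCPBA/NaHCO3 (CH2Cl2, 0 °C) is directed by the hydroxyl group in the conformer fixed by 1,3-allylic strain with the cis methyl group, and gives the threo epoxy alcohol F5. Pd(PPh3)4 and K2CO3 in MeOH remove the allyl group, and the released phenoxide opens the epoxide 5-exo-tet at its secondary carbon with inversion. This gives the (2S,3S) trans compound 12 and makes steps 4 to 7 unnecessary.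

**Step 5.** The allylic oxygen may steer the oxygen nucleophile to the terminal carbon. The hindered vinyl group may coordinate poorly. The Lewis acidic medium may cause loss of the silyl group followed by elimination across C2–C3.

The fallback sets out from 9 and comes back at 10. Mukaiyama hydration [Co(acac)2, PhSiH3, O2, THF/iPrOH] is a radical Markovnikov process that ignores the allylic oxygen, and it gives the secondary alcohol F6 as a mixture of carbinol epimers. Dess–Martin periodinane (NaHCO3, CH2Cl2) oxidises both epimers to 10.

**Step 6.** Enolisation at C2 followed by E1cB loss of silanolate and aromatisation of the furan ring may compete, as may addition to the aryl ketone.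

The fallback sets out from 10 and comes back at 11. The non-basic Lombardo methylenation (Zn, CH2Br2, TiCl4, THF/CH2Cl2, 0 °C to rt) converts the aliphatic ketone into the isopropenyl compound F7, the aryl ketone being shielded as its metal phenoxide chelate. Mukaiyama hydration [Co(acac)2, PhSiH3, O2] then places the hydroxyl on the tertiary carbon to give 11.

**Further compounds**
F1 | step 3 | 3-acetyl-6-(allyloxy)-2-hydroxybenzaldehyde | CC(=O)c1ccc(OCC=C)c(C=O)c1O
F2 | step 3 | racemic 1-[4-(allyloxy)-2-hydroxy-3-(1-hydroxy-3-methylbut-2-en-1-yl)phenyl]ethanone | CC(=O)c1ccc(OCC=C)c(C(O)C=C(C)C)c1O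
F3 | step 3 | 1-{4-(allyloxy)-3-[(R)-[(2R)-3,3-dimethyloxiran-2-yl](hydroxy)methyl]-2-hydroxyphenyl}ethanone (erythro, discarded) | CC(=O)c1ccc(OCC=C)c([C@@H](O)[C@H]2OC2(C)C)c1O
F4 | step 3 | 1-{4-(allyloxy)-2-hydroxy-3-[(1R)-1-hydroxy-3-methylbut-2-en-1-yl]phenyl}ethanone | CC(=O)c1ccc(OCC=C)c([C@H](O)C=C(C)C)c1O
F5 | step 3 | 1-{4-(allyloxy)-3-[(S)-[(2R)-3,3-dimethyloxiran-2-yl](hydroxy)methyl]-2-hydroxyphenyl}ethanone (threo) | CC(=O)c1ccc(OCC=C)c([C@H](O)[C@H]2OC2(C)C)c1O
F6 | step 5 | 1-[(2R,3S)-3-(tert-butyldimethylsilyloxy)-4-hydroxy-2-(1-hydroxyethyl)-2,3-dihydro-1-benzofuran-5-yl]ethanone (carbinol epimers) | CC(O)[C@H]1Oc2ccc(C(C)=O)c(O)c2[C@@H]1O[Si](C)(C)C(C)(C)C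
F7 | step 6 | 1-[(2R,3S)-3-(tert-butyldimethylsilyloxy)-4-hydroxy-2-(prop-1-en-2-yl)-2,3-dihydro-1-benzofuran-5-yl]ethanone | C=C(C)[C@H]1Oc2ccc(C(C)=O)c(O)c2[C@@H]1O[Si](C)(C)C(C)(C)C
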